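**Retrosynthetic overview**
- Avoided: guanidine/enaminone pyrimidine synthesis on a 3-acyl-5,6-dibromoindole, and any cross-coupling of the indole C3–pyrimidine C4' bond. That bond is bought as the C–CH3 bond of 2-amino-4-methylpyrimidine.
- Meridianin F ⇒ (N1–C2) reductive cyclisation of an o-nitroaryl dimethylamino-enamine whose alpha carbon already carries the pyrimidine (alpha-hetaryl Leimgruber–Batcho).
- Enamine ⇒ (C2=C3, one carbon from DMF dimethyl acetal) 4-(4,5-dibromo-2-nitrobenzyl)pyrimidine.
- Benzylpyrimidine ⇒ (C3–C3a, key step) SNAr of the laterally metalated, amidine-masked 2-amino-4-methylpyrimidine on 1,2-dibromo-4-fluoro-5-nitrobenzene. Both bromines are placed unambiguously by nitration of 1,2-dibromo-4-fluorobenzene.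
- Ring order: the benzene and pyrimidine rings are purchased. The pyrrole ring is the only ring formed, in the last step.

Assumption: the target has no stereocentre or stereoaxis, so no enantiomer has to be controlled; only C=N and C=C geometries of intermediates are specified, and these are lost before the target.

**Step 1**
Reactants: 1 1,2-dibromo-4-fluorobenzene
Product: 2 1,2-dibromo-4-fluoro-5-nitrobenzene
Conditions: fuming HNO3 (1.2 equiv), conc. H2SO4, 0 °C to rt, 3 h
Reagents that add atoms: nitric acid, O[N+](=O)[O-]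
Why: Electrophilic aromatic nitration: C5 is ortho to F and para to the C2 bromine and, unlike C3, is not wedged between two halogens, so NO2+ enters there and fixes the later 5,6-dibromo pattern (the same regiochemistry as in the nitration of 3,4-dichlorofluorobenzene); no stereocentre is formed.

**Step 2**
Reactants: 3 2-amino-4-methylpyrimidine
Product: 4 (E)-N,N-dimethyl-N'-(4-methylpyrimidin-2-yl)formimidamide
Conditions: Me2NCH(OMe)2 (1.2 equiv), toluene, 100 °C, 3 h
Reagents that add atoms: N,N-dimethylformamide dimethyl acetal, COC(OC)N(C)C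
Why: Amide-acetal condensation: the exocyclic NH2 exchanges both methoxy groups well below the temperature at which the 4-methyl group would condense, giving the base-stable (E)-formamidine that removes both acidic N–H protons before the carbanion step.

**Step 3 (key step)**
Reactants: 4 (E)-N,N-dimethyl-N'-(4-methylpyrimidin-2-yl)formimidamide; 2 1,2-dibromo-4-fluoro-5-nitrobenzene
Product: 7 (E)-N'-[4-(4,5-dibromo-2-nitrobenzyl)pyrimidin-2-yl]-N,N-dimethylformimidamide, via sodium azaallyl anion 5 (not isolated), via sodium salt of coupled product 6 (not isolated)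
Conditions: 4 (1.1 equiv), NaN(SiMe3)2 (2.3 equiv), THF, −78 °C, 30 min; then 2 in THF, −78 to 0 °C, 2 h (argon); AcOH quench
Reagents that add atoms: none
Why: Lateral metalation followed by SNAr: the soft anion 5, delocalised over both ring nitrogens, displaces the fluoride ortho to NO2 through a Meisenheimer adduct (F reacts far faster than the Br para to NO2, and adducts at C–H positions are reversible), while the second equivalent of the hindered base stores the much more acidic product as its inert anion 6 until the quench.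

**Step 4**
Reactants: 7 (E)-N'-[4-(4,5-dibromo-2-nitrobenzyl)pyrimidin-2-yl]-N,N-dimethylformimidamide
Product: 8 (E)-N'-{4-[(E)-1-(4,5-dibromo-2-nitrophenyl)-2-(dimethylamino)ethenyl]pyrimidin-2-yl}-N,N-dimethylformimidamide
Conditions: Me2NCH(OMe)2 (3 equiv), DMF, 80 °C, 5 h
Reagents that add atoms: N,N-dimethylformamide dimethyl acetal, COC(OC)N(C)C
Why: Leimgruber–Batcho-type enamine formation: the CH2 flanked by o-nitrophenyl and pyrimidin-4-yl is far more acidic than an o-nitrotoluene methyl, so it condenses at only 80 °C (as 2-nitrophenylacetates and 2-nitrophenylacetonitriles do), which keeps the Br para to NO2 safe from Me2NH or methoxide; the push-pull C=C geometry (drawn E) is irrelevant because it is lost on cyclisation.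

**Step 5**
Reactants: 8 (E)-N'-{4-[(E)-1-(4,5-dibromo-2-nitrophenyl)-2-(dimethylamino)ethenyl]pyrimidin-2-yl}-N,N-dimethylformimidamide
Product: 11 meridianin F [4-(5,6-dibromo-1H-indol-3-yl)pyrimidin-2-amine], via amino enamine 9 (not isolated), via amidine-masked indolylpyrimidine 10 (not isolated)
Conditions: Fe powder (8 equiv), AcOH/EtOH 1:1, 80 °C, 2 h; filter, concentrate; then 7 M NH3 in MeOH, 50 °C, 12 h
Reagents that add atoms: none
Why: Leimgruber–Batcho reductive cyclisation: Béchamp-type Fe/AcOH reduction converts NO2 into NH2 without touching the aryl bromides, the aniline nitrogen adds to the protonated enamine carbon and expels Me2NH to aromatise with the pyrimidine fixed at C3, and methanolic ammonia then removes the formamidine by transamidination; no stereocentre is created.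

**Compound list**
1 | 1,2-dibromo-4-fluorobenzene | Fc1ccc(Br)c(Br)c1 | starting material
2 | 1,2-dibromo-4-fluoro-5-nitrobenzene | Fc1cc(Br)c(Br)cc1[N+](=O)[O-] | intermediate
3 | 2-amino-4-methylpyrimidine | Cc1ccnc(N)n1 | starting material
4 | (E)-N,N-dimethyl-N'-(4-methylpyrimidin-2-yl)formimidamide | CN(C)/C=N/c1nccc(C)n1 | intermediate
5 | sodium [2-{(E)-[(dimethylamino)methylidene]amino}pyrimidin-4-yl]methanide (azaallyl anion of 4, not isolated) | CN(C)/C=N/c1nccc([CH2-])n1.[Na+] | intermediate
6 | sodium (4,5-dibromo-2-nitrophenyl)[2-{(E)-[(dimethylamino)methylidene]amino}pyrimidin-4-yl]methanide (anion of 7, not isolated) | CN(C)/C=N/c1nccc([CH-]c2cc(Br)c(Br)cc2[N+](=O)[O-])n1.[Na+] | intermediate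
7 | (E)-N'-[4-(4,5-dibromo-2-nitrobenzyl)pyrimidin-2-yl]-N,N-dimethylformimidamide | CN(C)/C=N/c1nccc(Cc2cc(Br)c(Br)cc2[N+](=O)[O-])n1 | intermediate
8 | (E)-N'-{4-[(E)-1-(4,5-dibromo-2-nitrophenyl)-2-(dimethylamino)ethenyl]pyrimidin-2-yl}-N,N-dimethylformimidamide | CN(C)/C=C(/c1ccnc(/N=C/N(C)C)n1)c1cc(Br)c(Br)cc1[N+](=O)[O-] | intermediate
9 | (E)-N'-{4-[(E)-1-(2-amino-4,5-dibromophenyl)-2-(dimethylamino)ethenyl]pyrimidin-2-yl}-N,N-dimethylformimidamide (not isolated) | CN(C)/C=C(/c1ccnc(/N=C/N(C)C)n1)c1cc(Br)c(Br)cc1N | intermediate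
10 | (E)-N'-[4-(5,6-dibromo-1H-indol-3-yl)pyrimidin-2-yl]-N,N-dimethylformimidamide (not isolated) | CN(C)/C=N/c1nccc(-c2c[nH]c3cc(Br)c(Br)cc23)n1 | intermediate
11 | meridianin F, 4-(5,6-dibromo-1H-indol-3-yl)pyrimidin-2-amine (achiral) | Nc1nccc(-c2c[nH]c3cc(Br)c(Br)cc23)n1 | target

**Totals**
Total step count: 5.
Longest linear sequence: 4 steps (1 → 2 → 7 → 8 → 11, or 3 → 4 → 7 → 8 → 11).

**Three steps most likely to fail**

Risk 1 (step 3). Possible failures are electron transfer from the carbanion to the nitroarene, attack at the Br para to NO2, and incomplete metalation.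
- The fallback sets out from 4 and comes back at 7. It replaces the hard carbanion by a stabilised ester enolate and removes the ester afterwards.
- Anion 5 (NaN(SiMe3)2, 2.2 equiv, THF, −78 °C) is C-acylated with Boc2O to give tert-butyl 2-(2-{(E)-[(dimethylamino)methylidene]amino}pyrimidin-4-yl)acetate F1.
- This ester and 2 are joined with Cs2CO3 in DMF at 40 °C (malonate-type SNAr) to give racemic tert-butyl 2-(4,5-dibromo-2-nitrophenyl)-2-(2-{(E)-[(dimethylamino)methylidene]amino}pyrimidin-4-yl)acetate F2.
- TFA/CH2Cl2 cleaves the tert-butyl ester to racemic 2-(4,5-dibromo-2-nitrophenyl)-2-(2-{(E)-[(dimethylamino)methylidene]amino}pyrimidin-4-yl)acetic acid F3, which decarboxylates on warming to 40 °C and delivers 7.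

Risk 2 (step 4). Possible failures are displacement of the Br para to NO2 by Me2NH or methoxide at 80 °C, C-methylation by the acetal, and slow condensation at the hindered CH2.
- The fallback sets out from 7 and comes back at 10. It swaps the hot, neutral amide-acetal condensation for a cold anionic Claisen-type formylation.
- KOt-Bu (2.2 equiv) and HCO2Et (5 equiv) in THF at 0 °C give (E)-N'-{4-[(Z)-1-(4,5-dibromo-2-nitrophenyl)-2-hydroxyethenyl]pyrimidin-2-yl}-N,N-dimethylformimidamide F4. This is the enol of the aryl(hetaryl)acetaldehyde, hydrogen-bonded to the ring nitrogen.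
- Fe/AcOH at 60 °C reduces it to (E)-N'-{4-[(Z)-1-(2-amino-4,5-dibromophenyl)-2-hydroxyethenyl]pyrimidin-2-yl}-N,N-dimethylformimidamide F5, which cyclodehydrates in the flask to 10.
- The ammonia stage of step 5 then follows.

Risk 3 (step 5). Possible failures are hydrolysis and deformylation of the enamine in hot aqueous acid before ring closure, arrest at the 1-hydroxyindole, and partial debromination.
- The fallback sets out from 7 and comes back at 10. It replaces the protic metal reduction by an anhydrous deoxygenative (Cadogan–Sundberg) cyclisation of an alpha-hetaryl-2-nitrostyrene.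
- Paraformaldehyde, K2CO3 and catalytic n-Bu4NI in toluene at 80 °C hydroxymethylate 7 to racemic (E)-N'-{4-[1-(4,5-dibromo-2-nitrophenyl)-2-hydroxyethyl]pyrimidin-2-yl}-N,N-dimethylformimidamide F6.
- This carbinol dehydrates under the same conditions (E1cB) to (E)-N'-{4-[1-(4,5-dibromo-2-nitrophenyl)ethenyl]pyrimidin-2-yl}-N,N-dimethylformimidamide F7.
- PPh3 (2.5 equiv) and MoO2Cl2(dmf)2 (5 mol %) in refluxing toluene strip both nitro oxygens and close the N1–C2 bond to give 10, with the aryl bromides untouched because no palladium is present.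

**Further compounds**
F1 | step 3 | tert-butyl 2-(2-{(E)-[(dimethylamino)methylidene]amino}pyrimidin-4-yl)acetate | CN(C)/C=N/c1nccc(CC(=O)OC(C)(C)C)n1
F2 | step 3 | tert-butyl 2-(4,5-dibromo-2-nitrophenyl)-2-(2-{(E)-[(dimethylamino)methylidene]amino}pyrimidin-4-yl)acetate (racemic) | CN(C)/C=N/c1nccc(C(C(=O)OC(C)(C)C)c2cc(Br)c(Br)cc2[N+](=O)[O-])n1
F3 | step 3 | 2-(4,5-dibromo-2-nitrophenyl)-2-(2-{(E)-[(dimethylamino)methylidene]amino}pyrimidin-4-yl)acetic acid (racemic) | CN(C)/C=N/c1nccc(C(C(=O)O)c2cc(Br)c(Br)cc2[N+](=O)[O-])n1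
F4 | step 4 | (E)-N'-{4-[(Z)-1-(4,5-dibromo-2-nitrophenyl)-2-hydroxyethenyl]pyrimidin-2-yl}-N,N-dimethylformimidamide | O/C=C(\c1ccnc(/N=C/N(C)C)n1)c1cc(Br)c(Br)cc1[N+](=O)[O-]
F5 | step 4 | (E)-N'-{4-[(Z)-1-(2-amino-4,5-dibromophenyl)-2-hydroxyethenyl]pyrimidin-2-yl}-N,N-dimethylformimidamide | O/C=C(\c1ccnc(/N=C/N(C)C)n1)c1cc(Br)c(Br)cc1N
F6 | step 5 | (E)-N'-{4-[1-(4,5-dibromo-2-nitrophenyl)-2-hydroxyethyl]pyrimidin-2-yl}-N,N-dimethylformimidamide (racemic) | CN(C)/C=N/c1nccc(C(CO)c2cc(Br)c(Br)cc2[N+](=O)[O-])n1
F7 | step 5 | (E)-N'-{4-[1-(4,5-dibromo-2-nitrophenyl)ethenyl]pyrimidin-2-yl}-N,N-dimethylformimidamide | CN(C)/C=N/c1nccc(C(=C)c2cc(Br)c(Br)cc2[N+](=O)[O-])n1
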